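**Retrosynthetic overview**
- The hexaene is cut at one sp2–sp2 single bond (Stille): a bromodienyl oxolane hydroxy acid plus a stannyl tetraenyl ene-dione.
- The ene-dione stannane comes from a sequential double Wittig of the butane-2,3-dione bis-ylide with a stannyl trienal and (R)-2-methylbutanal.
- The oxolane is made by oxidative ring contraction (1,2-shift of the ring oxygen, C1 to C2) of a 4-acetoxy-3,4-dihydro-2H-pyran; this sets C2′ and leaves C1 as the future carboxyl group.
- The dihydropyran comes from a dihydropyranone made by a catalytic asymmetric aldol/cyclisation of 4-methoxybut-3-en-2-one with 5-bromopentadienal (sets C5′); cis-selective reduction sets C3′.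
- Ring order: the six-membered oxacycle is built first, then contracted to the only ring of the target; both polyene pieces derive from glutaconaldehyde potassium salt.

Assumption: glutaconaldehyde potassium salt and (R)-2-methylbutan-1-ol are bought as catalogue chemicals.

**Step 1**
Reactants: 1 glutaconaldehyde potassium salt
Product: 2 (2E,4E)-5-bromopenta-2,4-dienal
Conditions: PPh3, Br2, CH2Cl2, 0 °C; then 1, 0 °C → rt
Reagents that add atoms: bromine BrBr (delivered as Ph3PBr2 formed in the flask)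
Why: O-phosphonium activation of the vinylogous carboxylate followed by bromide addition–elimination (vinylogous Appel-type deoxybromination) gives the thermodynamic E,E-bromodienal.

**Step 2**
Reactants: 2 (2E,4E)-5-bromopenta-2,4-dienal; 3 (E)-4-methoxybut-3-en-2-one
Product: 5 (2R)-2-[(1E,3E)-4-bromobuta-1,3-dien-1-yl]-2,3-dihydro-4H-pyran-4-one, via aldol adduct 4 (not isolated)
Conditions: (S,S)-ProPhenol (10 mol%), Et2Zn (20 mol%), 4 Å MS, THF, −20 °C, 3 (5 equiv); then TFA (0.2 equiv), CH2Cl2, 0 °C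
Reagents that add atoms: none
Why: Proposed new method: the dinuclear Zn–ProPhenol catalyst deprotonates the only enolisable position of 3 (the α′-methyl group) to give, catalytically, a chiral zinc analogue of Danishefsky's diene, which adds to the Zn-bound aldehyde on its Re face to set C5′ (R), and TFA then drives 6-endo oxa-Michael addition/loss of MeOH to the dihydropyranone; the closest known reactions are the ProPhenol direct aldol of methyl ynones and methyl vinyl ketone and the aldol/TFA manifold of the Danishefsky hetero-Diels–Alder reaction (the ligand antipode is used if the facial sense inverts, as it does between aryl ketone and ynone donors).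

**Step 3**
Reactants: 5 (2R)-2-[(1E,3E)-4-bromobuta-1,3-dien-1-yl]-2,3-dihydro-4H-pyran-4-one
Product: 7 (2R,4R)-2-[(1E,3E)-4-bromobuta-1,3-dien-1-yl]-3,4-dihydro-2H-pyran-4-yl acetate, via cis-allylic alcohol 6 (not isolated)
Conditions: DIBAL-H, CH2Cl2, −78 °C; then pyridine, DMAP, Ac2O, −78 → 0 °C
Reagents that add atoms: acetic anhydride CC(=O)OC(C)=O
Why: 1,2-reduction with axial hydride delivery gives the equatorial alcohol cis to the dienyl group (sets C3′), and the aluminium alkoxide is acetylated in the same flask (Rychnovsky-type reductive acetylation); the electron-poor acetate is chosen because a free or electron-rich 3-oxygen diverts the next step to the enone.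

**Step 4**
Reactants: 7 (2R,4R)-2-[(1E,3E)-4-bromobuta-1,3-dien-1-yl]-3,4-dihydro-2H-pyran-4-yl acetate
Product: 10 (2R,3R,5R)-5-[(1E,3E)-4-bromobuta-1,3-dien-1-yl]-3-hydroxyoxolane-2-carboxylic acid, via acetoxy aldehyde 8 (not isolated), via acetoxy acid 9 (not isolated)
Conditions: PhI(OH)OTs, 3 Å MS, MeCN, −30 → 0 °C; then NaClO2, NaH2PO4, 2-methyl-2-butene, tBuOH/H2O, 0 °C; then LiOH (aq), rt; HCl to pH 3
Reagents that add atoms: [hydroxy(tosyloxy)iodo]benzene Cc1ccc(cc1)S(=O)(=O)OI(O)c1ccccc1; sodium chlorite [Na+].[O-]Cl=O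
Why: Hypervalent-iodine oxidative ring contraction of a glycal: the iodane adds to C2 anti to the acetate, the antiperiplanar ring oxygen shifts from C1 to C2 with inversion as PhI leaves (six- to five-membered ring, C2′ set trans to the 3-oxygen), and the elimination-prone β-acetoxy aldehyde is oxidised at once (Pinnick) and saponified in the same flask.

**Step 5**
Reactants: 2 (2E,4E)-5-bromopenta-2,4-dienal; 11 (Z)-1-bromo-2-ethoxyethene
Product: 13 (2E,4E,6E)-7-bromohepta-2,4,6-trienal, via hydroxy enol ether 12 (not isolated)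
Conditions: 11, nBuLi, Et2O, −78 °C; then 2, −78 °C; then 1 M HCl, THF, 0 °C
Reagents that add atoms: water O
Why: Two-carbon aldehyde homologation (Wollenberg/Schlosser): (Z)-2-ethoxyvinyllithium adds 1,2 to the aldehyde and the γ-hydroxy enol ether undergoes acid-mediated allylic transposition/hydrolysis to the E-enal.

**Step 6**
Reactants: 13 (2E,4E,6E)-7-bromohepta-2,4,6-trienal
Product: 14 (2E,4E,6E)-7-(tributylstannyl)hepta-2,4,6-trienal
Conditions: (Bu3Sn)2 (2 equiv), PdCl2(PPh3)2 (5 mol%), THF, 55 °C, dark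
Reagents that add atoms: hexabutylditin CCCC[Sn](CCCC)(CCCC)[Sn](CCCC)(CCCC)CCCC
Why: Pd(0)-catalysed stannylation of an activated alkenyl bromide with a distannane (Stille-type) proceeds with retention of the E geometry; excess distannane suppresses homocoupling.

**Step 7**
Reactants: 15 1,4-dibromobutane-2,3-dione
Product: 17 1,4-bis(triphenyl-λ5-phosphanylidene)butane-2,3-dione, via bisphosphonium dibromide 16 (not isolated)
Conditions: PPh3 (2.05 equiv), CH2Cl2, rt; then 2 M NaOH (aq), 0 °C
Reagents that add atoms: triphenylphosphine c1ccc(cc1)P(c1ccccc1)c1ccccc1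
Why: SN2 quaternisation of PPh3 by the α-bromo ketone termini and deprotonation give the acyl-stabilised bis-ylide (Wittig reagent synthesis).

**Step 8**
Reactants: 14 (2E,4E,6E)-7-(tributylstannyl)hepta-2,4,6-trienal; 17 1,4-bis(triphenyl-λ5-phosphanylidene)butane-2,3-dione; 18 (R)-2-methylbutan-1-ol
Product: 21 (3R,4E,8E,10E,12E,14E)-3-methyl-15-(tributylstannyl)pentadeca-4,8,10,12,14-pentaene-6,7-dione, via stannyl keto-ylide 19 (not isolated), via (R)-2-methylbutanal 20 (not isolated)
Conditions: 14, 17 (1.3 equiv), CH2Cl2, 35 °C, dark; then CH2Cl2 solution of 20 (4 equiv; from 18, TEMPO 5 mol%, PhI(OAc)2, rt, NaHCO3 wash), 35 °C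
Reagents that add atoms: none
Why: Sequential E-selective Wittig olefination in which the more nucleophilic bis-ylide takes the poorly electrophilic trienal first and the deactivated mono-ylide then takes the more electrophilic aliphatic aldehyde, which is made by TEMPO/PhI(OAc)2 oxidation without loss of the α-stereocentre.

**Step 9**
Reactants: 10 (2R,3R,5R)-5-[(1E,3E)-4-bromobuta-1,3-dien-1-yl]-3-hydroxyoxolane-2-carboxylic acid; 21 (3R,4E,8E,10E,12E,14E)-3-methyl-15-(tributylstannyl)pentadeca-4,8,10,12,14-pentaene-6,7-dione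
Product: 22 (2R,3R,5R)-3-hydroxy-5-[(1E,3E,5E,7E,9E,11E,15E,17R)-17-methyl-13,14-dioxononadeca-1,3,5,7,9,11,15-heptaen-1-yl]oxolane-2-carboxylic acid
Conditions: Pd2(dba)3 (5 mol%), AsPh3 (40 mol%), iPr2NEt (1.2 equiv), DMF/THF, rt, dark; pH 4 buffer work-up
Reagents that add atoms: none
Why: Stille coupling of a dienyl bromide with a polyenyl stannane is stereoretentive and tolerates the free hydroxyl, the carboxylate (held as its ammonium salt to prevent protodestannylation) and the dione.

**Compound list**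
1 | glutaconaldehyde potassium salt [potassium (1E,3E)-5-oxopenta-1,3-dien-1-olate] | [K+].[O-]/C=C/C=C/C=O | starting material
2 | (2E,4E)-5-bromopenta-2,4-dienal | O=C/C=C/C=C/Br | intermediate
3 | (E)-4-methoxybut-3-en-2-one | CO/C=C/C(C)=O | starting material
4 | (1E,5R,6E,8E)-9-bromo-5-hydroxy-1-methoxynona-1,6,8-trien-3-one | Br/C=C/C=C/[C@H](O)CC(=O)/C=C/OC | intermediate
5 | (2R)-2-[(1E,3E)-4-bromobuta-1,3-dien-1-yl]-2,3-dihydro-4H-pyran-4-one | Br/C=C/C=C/[C@H]1CC(=O)C=CO1 | intermediate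
6 | (2R,4R)-2-[(1E,3E)-4-bromobuta-1,3-dien-1-yl]-3,4-dihydro-2H-pyran-4-ol (present as its diisobutylaluminium alkoxide) | Br/C=C/C=C/[C@H]1C[C@@H](O)C=CO1 | intermediate
7 | (2R,4R)-2-[(1E,3E)-4-bromobuta-1,3-dien-1-yl]-3,4-dihydro-2H-pyran-4-yl acetate | Br/C=C/C=C/[C@H]1C[C@@H](OC(C)=O)C=CO1 | intermediate
8 | (2R,3R,5R)-5-[(1E,3E)-4-bromobuta-1,3-dien-1-yl]-2-formyloxolan-3-yl acetate | Br/C=C/C=C/[C@H]1C[C@@H](OC(C)=O)[C@H](C=O)O1 | intermediate
9 | (2R,3R,5R)-3-acetoxy-5-[(1E,3E)-4-bromobuta-1,3-dien-1-yl]oxolane-2-carboxylic acid | Br/C=C/C=C/[C@H]1C[C@@H](OC(C)=O)[C@H](C(=O)O)O1 | intermediate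
10 | (2R,3R,5R)-5-[(1E,3E)-4-bromobuta-1,3-dien-1-yl]-3-hydroxyoxolane-2-carboxylic acid | Br/C=C/C=C/[C@H]1C[C@@H](O)[C@H](C(=O)O)O1 | intermediate
11 | (Z)-1-bromo-2-ethoxyethene | CCO/C=C\Br | starting material
12 | (1Z,4E,6E)-7-bromo-1-ethoxyhepta-1,4,6-trien-3-ol (racemic at C3) | CCO/C=C\C(O)/C=C/C=C/Br | intermediate
13 | (2E,4E,6E)-7-bromohepta-2,4,6-trienal | O=C/C=C/C=C/C=C/Br | intermediate
14 | (2E,4E,6E)-7-(tributylstannyl)hepta-2,4,6-trienal | O=C/C=C/C=C/C=C/[Sn](CCCC)(CCCC)CCCC | intermediate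
15 | 1,4-dibromobutane-2,3-dione | BrCC(=O)C(=O)CBr | starting material
16 | (2,3-dioxobutane-1,4-diyl)bis(triphenylphosphonium) dibromide | [Br-].[Br-].O=C(C[P+](c1ccccc1)(c1ccccc1)c1ccccc1)C(=O)C[P+](c1ccccc1)(c1ccccc1)c1ccccc1 | intermediate
17 | 1,4-bis(triphenyl-λ5-phosphanylidene)butane-2,3-dione | O=C(C=P(c1ccccc1)(c1ccccc1)c1ccccc1)C(=O)C=P(c1ccccc1)(c1ccccc1)c1ccccc1 | intermediate
18 | (R)-2-methylbutan-1-ol | CC[C@@H](C)CO | starting material
19 | (4E,6E,8E,10E)-11-(tributylstannyl)-1-(triphenyl-λ5-phosphanylidene)undeca-4,6,8,10-tetraene-2,3-dione | O=C(C=P(c1ccccc1)(c1ccccc1)c1ccccc1)C(=O)/C=C/C=C/C=C/C=C/[Sn](CCCC)(CCCC)CCCC | intermediate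
20 | (R)-2-methylbutanal | CC[C@@H](C)C=O | intermediate
21 | (3R,4E,8E,10E,12E,14E)-3-methyl-15-(tributylstannyl)pentadeca-4,8,10,12,14-pentaene-6,7-dione | CC[C@@H](C)/C=C/C(=O)C(=O)/C=C/C=C/C=C/C=C/[Sn](CCCC)(CCCC)CCCC | intermediate
22 | (2R,3R,5R)-3-hydroxy-5-[(1E,3E,5E,7E,9E,11E,15E,17R)-17-methyl-13,14-dioxononadeca-1,3,5,7,9,11,15-heptaen-1-yl]oxolane-2-carboxylic acid | CC[C@@H](C)/C=C/C(=O)C(=O)/C=C/C=C/C=C/C=C/C=C/C=C/[C@H]1C[C@@H](O)[C@H](C(=O)O)O1 | target

**Step count and risks**
Total: 9 steps. Longest linear sequence: 5 steps (steps 1, 5, 6, 8, 9; the oxolane branch 1, 2, 3, 4, 9 is equally long).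

The three steps most likely to fail:

Step 2 (the proposed new step). The β-methoxy enone is untested as a ProPhenol donor, so enolisation may be slow or the enantioselectivity low. The fallback uses known chemistry and sets out from 3 and 2. Ketone 3 is silylated (TMSCl, Et3N, ZnCl2) to Danishefsky's diene F1. F1 and 2 then undergo the Jacobsen (salen)Cr(III)BF4-catalysed hetero-Diels–Alder reaction (catalyst enantiomer chosen for the R adduct) to the silyl enol ether cycloadduct F2. TFA converts F2 into 5, where the route is rejoined.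

Step 4. The iodane may attack the bromodiene, the liberated TsOH may trigger Ferrier ionisation of the allylic acetate, or the aldehyde may eliminate acetic acid before it is oxidised. The fallback replaces the oxidative trigger by a sulfonate leaving group and sets out from 7. DMDO epoxidises 7 anti to the acetate to the 1,2-anhydro pyranose F3, and methanol opens it to the methyl glycoside F4 with an equatorial 2-hydroxyl. Tf2O/pyridine gives the triflate F5, and warming in methanol with 2,6-lutidine effects the solvolytic ring contraction to the dimethyl acetal F6. Aqueous TFA liberates 8, which re-enters step 4 at the chlorite stage.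

Step 8. The stannyl polyene may not survive two olefinations, or the second Wittig may stall. The fallback installs the dione after the cross-coupling and sets out from 10 and 14. Their Stille coupling gives the pentaenal acid F7. Its diisopropylethylammonium salt reacts with 17 to the keto-ylide acid F8, and aldehyde 20 then completes the sequence directly at 22.

**Further compounds**
F1 | step 2 | (E)-1-methoxy-3-(trimethylsilyloxy)buta-1,3-diene | CO/C=C/C(=C)O[Si](C)(C)C
F2 | step 2 | {[(2R)-2-[(1E,3E)-4-bromobuta-1,3-dien-1-yl]-6-methoxy-3,6-dihydro-2H-pyran-4-yl]oxy}trimethylsilane (anomeric mixture) | Br/C=C/C=C/[C@H]1CC(O[Si](C)(C)C)=CC(OC)O1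
F3 | step 4 | 3-[(1E,3E)-4-bromobuta-1,3-dien-1-yl]-2,7-dioxabicyclo[4.1.0]heptan-5-yl acetate, epoxide oxygen trans to the acetoxy and dienyl groups | Br/C=C/C=C/[C@H]1C[C@@H](OC(C)=O)[C@@H]2O[C@@H]2O1
F4 | step 4 | (2S,3S,4R,6R)-6-[(1E,3E)-4-bromobuta-1,3-dien-1-yl]-3-hydroxy-2-methoxyoxan-4-yl acetate | Br/C=C/C=C/[C@H]1C[C@@H](OC(C)=O)[C@H](O)[C@@H](OC)O1
F5 | step 4 | (2S,3S,4R,6R)-6-[(1E,3E)-4-bromobuta-1,3-dien-1-yl]-2-methoxy-3-[(trifluoromethanesulfonyl)oxy]oxan-4-yl acetate | Br/C=C/C=C/[C@H]1C[C@@H](OC(C)=O)[C@H](OS(=O)(=O)C(F)(F)F)[C@@H](OC)O1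
F6 | step 4 | (2R,3R,5R)-5-[(1E,3E)-4-bromobuta-1,3-dien-1-yl]-2-(dimethoxymethyl)oxolan-3-yl acetate | Br/C=C/C=C/[C@H]1C[C@@H](OC(C)=O)[C@H](C(OC)OC)O1
F7 | step 8 | (2R,3R,5R)-3-hydroxy-5-[(1E,3E,5E,7E,9E)-11-oxoundeca-1,3,5,7,9-pentaen-1-yl]oxolane-2-carboxylic acid | O=C/C=C/C=C/C=C/C=C/C=C/[C@H]1C[C@@H](O)[C@H](C(=O)O)O1
F8 | step 8 | (2R,3R,5R)-3-hydroxy-5-[(1E,3E,5E,7E,9E,11E)-13,14-dioxo-15-(triphenyl-λ5-phosphanylidene)pentadeca-1,3,5,7,9,11-hexaen-1-yl]oxolane-2-carboxylic acid | O=C(C=P(c1ccccc1)(c1ccccc1)c1ccccc1)C(=O)/C=C/C=C/C=C/C=C/C=C/C=C/[C@H]1C[C@@H](O)[C@H](C(=O)O)O1
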